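**Retrosynthetic overview**
1. Target 29 ⇐ 28 by late epoxidation of C1=C10; 28 ⇐ 26 by desilylation and oxidation of C15.
2. 26 ⇐ seco-aldehyde 22: the C7–C8 bond closes the ten-membered ring by SmI2 ketyl-radical addition to C7 of a 3-(acetoxymethyl)butenolide; loss of acetate gives the exo-methylene and the Sm alkoxide is esterified in the flask.
3. 22 ⇐ vinyl iodide–butenolide 12 + aldehyde 18 (C3–C4 bond, asymmetric Nozaki–Hiyama–Kishi coupling).
4. 12 ⇐ but-2-yne-1,4-diol + methyl propiolate + formaldehyde; 18 ⇐ 4,4-dimethoxybut-1-yne + AlMe3 + oxirane.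
5. Ring order: γ-lactone (as butenolide) first, ten-membered carbocycle second, epoxide last.

Numbering: germacrane numbering of the target is used throughout (ring C1–C10; lactone C6–O–C12(=O)–C11(=C13)–C7; C14 = methyl on C10; C15 = formyl carbon on C4).
Assumption: in the two ligand-controlled additions (steps 4 and 9) the named ligand antipode is taken to be the one that gives the drawn configuration (Si-face alkynylation of 5, Re-face alkenylation of 18); both antipodes of each ligand are available.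

Step 1
Reactants: 1 but-2-yne-1,4-diol
Product: 2 4-[(tert-butyldimethylsilyl)oxy]but-2-yn-1-ol
Conditions: NaH (1.0 equiv), THF, 0 °C to rt; TBSCl (1.0 equiv), rt
Reagents that add atoms: tert-butyldimethylsilyl chloride, CC(C)(C)[Si](C)(C)Cl
Why: Monosilylation of the mono-sodium alkoxide of a symmetric diol (Williamson-type, McDougal protocol) stops at the mono-ether; no stereocentre is formed.

Step 2
Reactants: 2 4-[(tert-butyldimethylsilyl)oxy]but-2-yn-1-ol
Product: 4 (2Z)-4-[(tert-butyldimethylsilyl)oxy]-3-iodobut-2-en-1-ol, via sodium alkoxyvinylalanate 3 (not isolated)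
Conditions: Red-Al (1.3 equiv), THF, 0 °C; then I2 (2 equiv), THF, −78 °C to 0 °C
Reagents that add atoms: iodine, II
Why: Hydroxyl-directed trans-hydroalumination of a propargylic alcohol puts H on C5 and Al on C4 in a five-membered alkoxyalanate, and iodinolysis with retention leaves iodine cis to C6, which fixes the later ring-cis C4=C5 geometry.

Step 3
Reactants: 4 (2Z)-4-[(tert-butyldimethylsilyl)oxy]-3-iodobut-2-en-1-ol
Product: 5 (2Z)-4-[(tert-butyldimethylsilyl)oxy]-3-iodobut-2-enal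
Conditions: MnO2 (15 equiv), CH2Cl2, rt, dark
Reagents that add atoms: none
Why: MnO2 oxidation of a primary allylic alcohol under neutral conditions gives the β-iodoenal without Z/E isomerisation or loss of the silyl ether.

Step 4
Reactants: 5 (2Z)-4-[(tert-butyldimethylsilyl)oxy]-3-iodobut-2-enal; 6 methyl propiolate
Product: 7 methyl (4R,5Z)-7-[(tert-butyldimethylsilyl)oxy]-4-hydroxy-6-iodohept-5-en-2-ynoate
Conditions: (S,S)-ProPhenol (15 mol %), ZnMe2 (3 equiv), Ph3PO (30 mol %), toluene, 4 °C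
Reagents that add atoms: none
Why: Zn–ProPhenol asymmetric alkynylation of an α,β-unsaturated aldehyde with methyl propiolate delivers the alkynyl group to the Si face under catalyst control and sets C6 as R; the vinyl iodide is inert to ZnMe2.

Step 5
Reactants: 7 methyl (4R,5Z)-7-[(tert-butyldimethylsilyl)oxy]-4-hydroxy-6-iodohept-5-en-2-ynoate; 8 formaldehyde (gas, from cracked paraformaldehyde)
Product: 11 (5S)-5-{(1Z)-3-[(tert-butyldimethylsilyl)oxy]-2-iodoprop-1-en-1-yl}-3-(hydroxymethyl)furan-2(5H)-one, via alpha-aluminated enoate 9 (not isolated), via bis(aluminium alkoxide) ester 10 (not isolated)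
Conditions: DIBAL-H (2.3 equiv), NMO (2.5 equiv), THF, 0 °C; HCHO (excess), 0 °C to rt; aq. Rochelle salt
Reagents that add atoms: none
Why: Reductive aldol by vinylalumination: syn-hydroalumination of the ynoate (H to C7, Al to C11) gives an α-alanyl enoate that adds to formaldehyde, and because syn addition leaves C6 cis to the ester the 6-O-aluminate lactonises to the butenolide; no stereocentre is touched (the descriptor changes only through CIP priorities).

Step 6
Reactants: 11 (5S)-5-{(1Z)-3-[(tert-butyldimethylsilyl)oxy]-2-iodoprop-1-en-1-yl}-3-(hydroxymethyl)furan-2(5H)-one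
Product: 12 {(5S)-5-[(1Z)-3-[(tert-butyldimethylsilyl)oxy]-2-iodoprop-1-en-1-yl]-2-oxo-2,5-dihydrofuran-3-yl}methyl acetate
Conditions: Ac2O (1.5 equiv), pyridine (3 equiv), CH2Cl2, 0 °C
Reagents that add atoms: acetic anhydride, CC(=O)OC(C)=O
Why: Acetylation of the only free (primary allylic) hydroxyl turns C13–O into the leaving group needed in step 11; the weak base at 0 °C avoids γ-deprotonation of the butenolide.

Step 7
Reactants: 13 4,4-dimethoxybut-1-yne; 14 oxirane
Product: 17 (3E)-6,6-dimethoxy-4-methylhex-3-en-1-ol, via alkenyldimethylalane 15 (not isolated), via lithium alkenylalanate 16 (not isolated)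
Conditions: AlMe3 (2.5 equiv), Cp2ZrCl2 (0.2 equiv), H2O (1 equiv), CH2Cl2, −23 °C; evaporate excess AlMe3; n-BuLi (1.1 equiv), THF, −78 °C; oxirane (3 equiv), −78 °C to 0 °C
Reagents that add atoms: trimethylaluminium, C[Al](C)C
Why: Negishi Zr-catalysed syn-carboalumination adds Me to the internal carbon and Al to the terminus (the low temperature spares the acetal), and the derived alanate opens oxirane with retention, giving the E-trisubstituted C1=C10 olefin and the C1–C2 bond in one flask.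

Step 8
Reactants: 17 (3E)-6,6-dimethoxy-4-methylhex-3-en-1-ol
Product: 18 (3E)-6,6-dimethoxy-4-methylhex-3-enal
Conditions: Dess–Martin periodinane (1.3 equiv), NaHCO3, CH2Cl2, 0 °C; used crude
Reagents that add atoms: none
Why: Dess–Martin oxidation under buffered, non-basic conditions gives the β,γ-unsaturated aldehyde without migration of the double bond into conjugation.

Step 9
Reactants: 12 {(5S)-5-[(1Z)-3-[(tert-butyldimethylsilyl)oxy]-2-iodoprop-1-en-1-yl]-2-oxo-2,5-dihydrofuran-3-yl}methyl acetate; 18 (3E)-6,6-dimethoxy-4-methylhex-3-enal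
Product: 19 {(5R)-5-[(1Z,3S,5E)-2-{[(tert-butyldimethylsilyl)oxy]methyl}-3-hydroxy-8,8-dimethoxy-6-methylocta-1,5-dien-1-yl]-2-oxo-2,5-dihydrofuran-3-yl}methyl acetate
Conditions: CrCl2 (10 mol %), (R)-Kishi oxazoline–sulfonamide ligand (12 mol %), proton sponge (12 mol %), NiCl2·2,9-dimethylphenanthroline (2 mol %), Mn (2 equiv), Cp2ZrCl2 (1.1 equiv), LiCl (2 equiv), MeCN, rt
Reagents that add atoms: none
Why: Catalytic asymmetric Nozaki–Hiyama–Kishi coupling: Ni inserts into the C4–I bond with retention, the alkenyl-Cr(III) sulfonamide complex adds to the Re face of the aldehyde under ligand control to set C3 as S, and the lactone, acetal, silyl ether and allylic acetate are tolerated at low Ni loading.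

Step 10
Reactants: 19 {(5R)-5-[(1Z,3S,5E)-2-{[(tert-butyldimethylsilyl)oxy]methyl}-3-hydroxy-8,8-dimethoxy-6-methylocta-1,5-dien-1-yl]-2-oxo-2,5-dihydrofuran-3-yl}methyl acetate
Product: 22 {(5R)-5-[(1Z,3S,5E)-2-{[(tert-butyldimethylsilyl)oxy]methyl}-6-methyl-8-oxo-3-[(triethylsilyl)oxy]octa-1,5-dien-1-yl]-2-oxo-2,5-dihydrofuran-3-yl}methyl acetate, via 3-O-triethylsilyl acetal 20 (not isolated), via collidinium salt 21 (not isolated)
Conditions: TESOTf (3 equiv), 2,4,6-collidine (4.5 equiv), CH2Cl2, −20 °C to 0 °C; then H2O, 0 °C to rt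
Reagents that add atoms: triethylsilyl trifluoromethanesulfonate, CC[Si](CC)(CC)OS(=O)(=O)C(F)(F)F; water, O
Why: Fujioka acetal cleavage: TESOTf/collidine silylates the C3 hydroxyl and converts the dimethyl acetal through a collidinium salt that water hydrolyses to the aldehyde, without protic acid (silyl ethers and allylic acetate kept) and with a base too weak to enolise the butenolide or conjugate the new aldehyde.

Step 11
Reactants: 22 {(5R)-5-[(1Z,3S,5E)-2-{[(tert-butyldimethylsilyl)oxy]methyl}-6-methyl-8-oxo-3-[(triethylsilyl)oxy]octa-1,5-dien-1-yl]-2-oxo-2,5-dihydrofuran-3-yl}methyl acetate; 23 methacryloyl chloride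
Product: 26 (3S,6R,7R,8R)-15-[(tert-butyldimethylsilyl)oxy]-8-(methacryloyloxy)-3-[(triethylsilyl)oxy]germacra-1(10)E,4Z,11(13)-trien-6,12-olide, via samarium enolate 24 (not isolated), via samarium alkoxide 25 (not isolated)
Conditions: 22 added over 8 h to SmI2 (2.5 equiv), THF (final 2 mM), −40 °C; then methacryloyl chloride (4 equiv), DMAP (0.3 equiv), −40 °C to 0 °C
Reagents that add atoms: none
Why: Proposed new method: SmI2 reduces the C8 aldehyde to a ketyl radical that adds 10-exo-trig to C7 of the butenolide (the only electron-poor alkene within reach; the Z-C4=C5 and E-C1=C10 olefins and the lactone ring pre-organise the chain), a second SmI2 turns the α-lactone radical into a Sm(III) enolate that expels acetate to give the exo-methylene, and the Sm alkoxide is acylated before it can translactonise; C7 is attacked anti to the C5 chain on C6 (6,7-trans lactone) and Sm(III) bridging the ketyl oxygen and the lactone carbonyl holds O8 syn to C11 (8R); the closest known reaction types are SmI2 ketyl–olefin couplings of aldehydes with butenolides and acrylates (intermolecular and up to eight-membered rings), SmI2 Barbier/Reformatsky closures of 9- to 11-membered rings and β-acetoxy elimination from samarium enolates.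

Step 12
Reactants: 26 (3S,6R,7R,8R)-15-[(tert-butyldimethylsilyl)oxy]-8-(methacryloyloxy)-3-[(triethylsilyl)oxy]germacra-1(10)E,4Z,11(13)-trien-6,12-olide
Product: 27 (3S,6R,7R,8R)-3,15-dihydroxy-8-(methacryloyloxy)germacra-1(10)E,4Z,11(13)-trien-6,12-olide
Conditions: HF·pyridine, pyridine, THF, 0 °C to rt
Reagents that add atoms: none
Why: Pyridine-buffered fluoride desilylation removes the TES and TBS ethers while the α-methylene lactone, the methacrylate and the alkenes are left alone.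

Step 13
Reactants: 27 (3S,6R,7R,8R)-3,15-dihydroxy-8-(methacryloyloxy)germacra-1(10)E,4Z,11(13)-trien-6,12-olide
Product: 28 (3S,6R,7R,8R)-3-hydroxy-8-(methacryloyloxy)-15-oxogermacra-1(10)E,4E,11(13)-trien-6,12-olide
Conditions: TEMPO (0.2 equiv), PhI(OAc)2 (1.2 equiv), CH2Cl2, rt
Reagents that add atoms: none
Why: TEMPO/PhI(OAc)2 (oxoammonium) oxidation is selective for the primary allylic alcohol over the secondary C3 carbinol and stops at the aldehyde; the enal keeps its geometry (CHO trans to C6 is also the thermodynamic arrangement).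

Step 14
Reactants: 28 (3S,6R,7R,8R)-3-hydroxy-8-(methacryloyloxy)-15-oxogermacra-1(10)E,4E,11(13)-trien-6,12-olide
Product: 29 (1R,3S,6R,7R,8R,10R)-1,10-epoxy-3-hydroxy-8-(methacryloyloxy)-15-oxogermacra-4E,11(13)-dien-6,12-olide (CNP0534814.1)
Conditions: mCPBA (1.1 equiv), Na2HPO4, CH2Cl2, 0 °C
Reagents that add atoms: meta-chloroperoxybenzoic acid, OOC(=O)c1cccc(Cl)c1
Why: Prilezhaev epoxidation picks the only electron-rich alkene (C1=C10; the enal, methylene lactone and methacrylate are electron-poor) and is expected to attack the exposed outer face of the E-olefin, which stands perpendicular to the mean ring plane, giving the trans 1β,10α-epoxide (1R,10R).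

**Compound list**
1 | but-2-yne-1,4-diol | OCC#CCO | starting material
2 | 4-[(tert-butyldimethylsilyl)oxy]but-2-yn-1-ol | OCC#CCO[Si](C)(C)C(C)(C)C | intermediate
3 | sodium alkoxyvinylalanate (five-membered O–Al–C4=C5–C6 ring, two 2-methoxyethoxy groups on Al) | [Na+].COCCO[Al-]1(OCCOC)OCC=C1CO[Si](C)(C)C(C)(C)C | intermediate
4 | (2Z)-4-[(tert-butyldimethylsilyl)oxy]-3-iodobut-2-en-1-ol | OC/C=C(\I)CO[Si](C)(C)C(C)(C)C | intermediate
5 | (2Z)-4-[(tert-butyldimethylsilyl)oxy]-3-iodobut-2-enal | O=C/C=C(\I)CO[Si](C)(C)C(C)(C)C | intermediate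
6 | methyl propiolate | C#CC(=O)OC | starting material
7 | methyl (4R,5Z)-7-[(tert-butyldimethylsilyl)oxy]-4-hydroxy-6-iodohept-5-en-2-ynoate | COC(=O)C#C[C@H](O)/C=C(\I)CO[Si](C)(C)C(C)(C)C | intermediate
8 | formaldehyde | C=O | starting material
9 | methyl (2E,4S,5Z)-2-(diisobutylalumanyl)-4-[(diisobutylalumanyl)oxy]-7-[(tert-butyldimethylsilyl)oxy]-6-iodohepta-2,5-dienoate (ester cis to C6) | COC(=O)/C(=C\[C@H](O[Al](CC(C)C)CC(C)C)/C=C(\I)CO[Si](C)(C)C(C)(C)C)[Al](CC(C)C)CC(C)C | intermediate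
10 | methyl (2Z,4S,5Z)-4-[(diisobutylalumanyl)oxy]-2-{[(diisobutylalumanyl)oxy]methyl}-7-[(tert-butyldimethylsilyl)oxy]-6-iodohepta-2,5-dienoate | COC(=O)/C(CO[Al](CC(C)C)CC(C)C)=C\[C@H](O[Al](CC(C)C)CC(C)C)/C=C(\I)CO[Si](C)(C)C(C)(C)C | intermediate
11 | (5S)-5-{(1Z)-3-[(tert-butyldimethylsilyl)oxy]-2-iodoprop-1-en-1-yl}-3-(hydroxymethyl)furan-2(5H)-one | OCC1=C[C@@H](/C=C(\I)CO[Si](C)(C)C(C)(C)C)OC1=O | intermediate
12 | {(5S)-5-[(1Z)-3-[(tert-butyldimethylsilyl)oxy]-2-iodoprop-1-en-1-yl]-2-oxo-2,5-dihydrofuran-3-yl}methyl acetate | CC(=O)OCC1=C[C@@H](/C=C(\I)CO[Si](C)(C)C(C)(C)C)OC1=O | intermediate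
13 | 4,4-dimethoxybut-1-yne | C#CCC(OC)OC | starting material
14 | oxirane | C1CO1 | starting material
15 | [(1E)-4,4-dimethoxy-2-methylbut-1-en-1-yl]dimethylalumane | COC(OC)C/C(C)=C/[Al](C)C | intermediate
16 | lithium butyl[(1E)-4,4-dimethoxy-2-methylbut-1-en-1-yl]dimethylaluminate | [Li+].CCCC[Al-](C)(C)/C=C(\C)CC(OC)OC | intermediate
17 | (3E)-6,6-dimethoxy-4-methylhex-3-en-1-ol | OCC/C=C(\C)CC(OC)OC | intermediate
18 | (3E)-6,6-dimethoxy-4-methylhex-3-enal | O=CC/C=C(\C)CC(OC)OC | intermediate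
19 | {(5R)-5-[(1Z,3S,5E)-2-{[(tert-butyldimethylsilyl)oxy]methyl}-3-hydroxy-8,8-dimethoxy-6-methylocta-1,5-dien-1-yl]-2-oxo-2,5-dihydrofuran-3-yl}methyl acetate | COC(OC)C/C(C)=C/C[C@H](O)/C(CO[Si](C)(C)C(C)(C)C)=C\[C@H]1OC(=O)C(COC(C)=O)=C1 | intermediate
20 | 3-O-triethylsilyl ether of 19 (acetal intact) | COC(OC)C/C(C)=C/C[C@H](O[Si](CC)(CC)CC)/C(CO[Si](C)(C)C(C)(C)C)=C\[C@H]1OC(=O)C(COC(C)=O)=C1 | intermediate
21 | N-(1-methoxyalkyl)-2,4,6-trimethylpyridinium triflate formed at C8 of 20 | COC(C/C(C)=C/C[C@H](O[Si](CC)(CC)CC)/C(CO[Si](C)(C)C(C)(C)C)=C\[C@H]1OC(=O)C(COC(C)=O)=C1)[n+]1c(C)cc(C)cc1C.[O-]S(=O)(=O)C(F)(F)F | intermediate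
22 | {(5R)-5-[(1Z,3S,5E)-2-{[(tert-butyldimethylsilyl)oxy]methyl}-6-methyl-8-oxo-3-[(triethylsilyl)oxy]octa-1,5-dien-1-yl]-2-oxo-2,5-dihydrofuran-3-yl}methyl acetate | O=CC/C(C)=C/C[C@H](O[Si](CC)(CC)CC)/C(CO[Si](C)(C)C(C)(C)C)=C\[C@H]1OC(=O)C(COC(C)=O)=C1 | intermediate
23 | methacryloyl chloride | C=C(C)C(Cl)=O | starting material
24 | cyclised bis(diiodosamarium) species: 8-O-SmI2 alkoxide and lactone enolate (C7–C8 formed, C13–OAc still present) | I[Sm](I)O[C@@H]1C/C(C)=C/C[C@H](O[Si](CC)(CC)CC)/C(CO[Si](C)(C)C(C)(C)C)=C\[C@H]2OC(O[Sm](I)I)=C(COC(C)=O)[C@@H]21 | intermediate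
25 | (3S,6R,7R,8R)-8-[(diiodosamario)oxy]-15-[(tert-butyldimethylsilyl)oxy]-3-[(triethylsilyl)oxy]germacra-1(10)E,4Z,11(13)-trien-6,12-olide | I[Sm](I)O[C@@H]1C/C(C)=C/C[C@H](O[Si](CC)(CC)CC)/C(CO[Si](C)(C)C(C)(C)C)=C\[C@H]2OC(=O)C(=C)[C@@H]21 | intermediate
26 | (3S,6R,7R,8R)-15-[(tert-butyldimethylsilyl)oxy]-8-(methacryloyloxy)-3-[(triethylsilyl)oxy]germacra-1(10)E,4Z,11(13)-trien-6,12-olide (trans-fused lactone) | C=C(C)C(=O)O[C@@H]1C/C(C)=C/C[C@H](O[Si](CC)(CC)CC)/C(CO[Si](C)(C)C(C)(C)C)=C\[C@H]2OC(=O)C(=C)[C@@H]21 | intermediate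
27 | (3S,6R,7R,8R)-3,15-dihydroxy-8-(methacryloyloxy)germacra-1(10)E,4Z,11(13)-trien-6,12-olide | C=C(C)C(=O)O[C@@H]1C/C(C)=C/C[C@H](O)/C(CO)=C\[C@H]2OC(=O)C(=C)[C@@H]21 | intermediate
28 | (3S,6R,7R,8R)-3-hydroxy-8-(methacryloyloxy)-15-oxogermacra-1(10)E,4E,11(13)-trien-6,12-olide (C4=C5 ring-cis) | C=C(C)C(=O)O[C@@H]1C/C(C)=C/C[C@H](O)/C(C=O)=C\[C@H]2OC(=O)C(=C)[C@@H]21 | intermediate
29 | (1R,3S,6R,7R,8R,10R)-1,10-epoxy-3-hydroxy-8-(methacryloyloxy)-15-oxogermacra-4E,11(13)-dien-6,12-olide (CNP0534814.1) | C=C(C)C(=O)O[C@@H]1C[C@@]2(C)O[C@@H]2C[C@H](O)/C(C=O)=C\[C@H]2OC(=O)C(=C)[C@@H]21 | target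

**Step count**
Total: 14 steps. Longest linear sequence: 12 steps (steps 1–6, then 9–14); steps 7–8 make the second fragment.

**Steps most likely to fail, with fallbacks**

Step 11 (ring closure). The ten-membered ketyl closure is unprecedented at this ring size, and the configuration at C8 rests on a chelation argument. Fallback: from 22 the SmI2 closure is run as described but quenched with aqueous NH4Cl instead of the acyl chloride. If the carbinol obtained is the C8 epimer, (3S,6R,7R,8S)-15-[(tert-butyldimethylsilyl)oxy]-8-hydroxy-3-[(triethylsilyl)oxy]germacra-1(10)E,4Z,11(13)-trien-6,12-olide F1, it is esterified with inversion by a Mitsunobu reaction with methacrylic acid (PPh3, DIAD, toluene, 0 °C). This replaces retentive acylation of the Sm alkoxide and comes back to the route at 26.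

Step 5 (vinylalumination with formaldehyde). The free γ-hydroxyl and the gaseous electrophile may give low conversion or ester reduction. Fallback: from 7, semi-hydrogenation (H2, Lindlar catalyst, quinoline, EtOAc) and spontaneous lactonisation give the α-unsubstituted butenolide (5S)-5-{(1Z)-3-[(tert-butyldimethylsilyl)oxy]-2-iodoprop-1-en-1-yl}furan-2(5H)-one F2. Conjugate addition of Me2AlSePh and trapping of the aluminium enolate with formaldehyde give the selenide (5R)-3-(hydroxymethyl)-5-{(1Z)-3-[(tert-butyldimethylsilyl)oxy]-2-iodoprop-1-en-1-yl}-4-(phenylselanyl)dihydrofuran-2(3H)-one F3. Oxidation with H2O2/pyridine and syn-elimination of the selenoxide restore the C7=C11 double bond and come back to the route at 11.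

Step 9 (asymmetric NHK). Ligand control on a trisubstituted (Z)-iodoalkene is uncertain, and the activated allylic acetate may suffer at Ni. Fallback: from 12 and 18, a ligand-free coupling (CrCl2 4 equiv, NiCl2 1 mol %, DMSO, rt) gives the C3-epimer mixture {(5R)-5-[(1Z,3RS,5E)-2-{[(tert-butyldimethylsilyl)oxy]methyl}-3-hydroxy-8,8-dimethoxy-6-methylocta-1,5-dien-1-yl]-2-oxo-2,5-dihydrofuran-3-yl}methyl acetate F4. Buffered Dess–Martin oxidation gives the enone {(5R)-5-[(1Z,5E)-2-{[(tert-butyldimethylsilyl)oxy]methyl}-8,8-dimethoxy-6-methyl-3-oxoocta-1,5-dien-1-yl]-2-oxo-2,5-dihydrofuran-3-yl}methyl acetate F5. Reduction with (R)-Me-CBS/catecholborane (toluene, −78 °C; the α-branched alkenyl group acts as the large substituent) gives the 3S alcohol and comes back to the route at 19.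

**Further compounds**
F1 | step 11 | (3S,6R,7R,8S)-15-[(tert-butyldimethylsilyl)oxy]-8-hydroxy-3-[(triethylsilyl)oxy]germacra-1(10)E,4Z,11(13)-trien-6,12-olide | O[C@H]1C/C(C)=C/C[C@H](O[Si](CC)(CC)CC)/C(CO[Si](C)(C)C(C)(C)C)=C\[C@H]2OC(=O)C(=C)[C@@H]21
F2 | step 5 | (5S)-5-{(1Z)-3-[(tert-butyldimethylsilyl)oxy]-2-iodoprop-1-en-1-yl}furan-2(5H)-one | O=C1C=C[C@@H](/C=C(\I)CO[Si](C)(C)C(C)(C)C)O1
F3 | step 5 | (5R)-3-(hydroxymethyl)-5-{(1Z)-3-[(tert-butyldimethylsilyl)oxy]-2-iodoprop-1-en-1-yl}-4-(phenylselanyl)dihydrofuran-2(3H)-one | OCC1C([Se]c2ccccc2)[C@@H](/C=C(\I)CO[Si](C)(C)C(C)(C)C)OC1=O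
F4 | step 9 | {(5R)-5-[(1Z,3RS,5E)-2-{[(tert-butyldimethylsilyl)oxy]methyl}-3-hydroxy-8,8-dimethoxy-6-methylocta-1,5-dien-1-yl]-2-oxo-2,5-dihydrofuran-3-yl}methyl acetate | COC(OC)C/C(C)=C/CC(O)/C(CO[Si](C)(C)C(C)(C)C)=C\[C@H]1OC(=O)C(COC(C)=O)=C1
F5 | step 9 | {(5R)-5-[(1Z,5E)-2-{[(tert-butyldimethylsilyl)oxy]methyl}-8,8-dimethoxy-6-methyl-3-oxoocta-1,5-dien-1-yl]-2-oxo-2,5-dihydrofuran-3-yl}methyl acetate | COC(OC)C/C(C)=C/CC(=O)/C(CO[Si](C)(C)C(C)(C)C)=C\[C@H]1OC(=O)C(COC(C)=O)=C1
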